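The runs were generated by integration for substances that don't exist.

1.57 times the free catalyst bought 0.9 percentage points of left-handed product at 12.0 h: that is the midnight run against the dawn run. Both are kinetic resolutions of the racemate, and the new flask is charged with 0.25 mM free catalyst.

| flask | left-handed substrate | right-handed substrate | gas | free catalyst | remark | time |
|---|---|---|---|---|---|---|
| dawn | 10 mM | 10 mM | 0.75 mM (held) | 0.35 mM | run made earlier |  |
| midnight | 10 mM | 10 mM | 0.75 mM (held) | 0.55 mM | run made earlier |  |
| flask | 10 mM | 10 mM | 0.75 mM (held) | 0.25 mM |  | 12 h |

| run | time / h | left-handed product / % | left-handed substrate / % |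
|---|---|---|---|
| dawn | 0.833 | 3.1 | 48.5 |
| dawn | 2.50 | 4.6 | 46.5 |
| dawn | 4.00 | 6.6 | 42.5 |
| dawn | 6.00 | 8.7 | 41.9 |
| dawn | 10.0 | 11.5 | 37.5 |
| dawn | 12.0 | 14.1 | 36.8 |
| midnight | 2.00 | 3.9 | 46.9 |
| midnight | 4.00 | 6.2 | 42.7 |
| midnight | 6.00 | 7.7 | 41.5 |
| midnight | 8.00 | 13.1 | 39.3 |
| midnight | 10.0 | 14.0 | 35.4 |
| midnight | 12.0 | 15.0 | 35.7 |

(scatter of a reading: 1 percentage point)

- free catalyst is single-handed; left-handed substrate and right-handed substrate are mirror images of each other, charged as a racemate, each of them at the stated concentration
- at the start none of coupling partner is dissolved
- the numbers in the tables scatter by 1 percentage point (one standard deviation)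
- steps thought possible: 2 free catalyst -> spent catalyst; coupling partner + free catalyst + right-handed substrate -> free catalyst + right-handed product; coupling partner + free catalyst + left-handed substrate -> free catalyst + left-handed product; gas <-> coupling partner

- ash: doubling the amount of free catalyst, all else as stated
- elm: doubling the transfer coefficient of the gas, all else as stated
- oak: doubling the saturation concentration of gas, all else as stated

1. amount of left-handed product at 12 h, in percent of the left-handed substrate and right-handed substrate together charged
2. the change that raises the amount of left-handed product at 12 h, in percent of the left-handed substrate and right-handed substrate together charged most ("none" if none brings more than 2 percentage points) (ash / elm / oak / none)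
3. amount of left-handed product at 12 h, in percent of the left-handed substrate and right-handed substrate together charged, after ash

Two chemists dispute the flask. The first says product follows the catalyst charge, so scaling dawn gives 10.1%. The second objects that the same scaling puts midnight at 22.2%, but it read 15.0%. At 4.00 h the runs read 6.6% and 6.2%, so she pools them into one curve and reads its bend.

Take y = Y·t/(t + T), where y is product, t is time, Y is the plateau, and T is the bend time. T equals the gain between two readings divided by the fall in the hourly average. The pooled readings are 6.40% and 14.5%, so T is 21.0 h. This is a rough reading, given the scatter. It gives no yield by itself. My own use of it is to carry a reading to another time, through the ratio of t/(t + T).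

The forecast takes the second side: 12.8% (10.8% to 14.3%), 14.8% after ash (13.3% to 16.5%), and oak best, “so catalyst is not the main limit”.

    2 free catalyst → spent catalyst (k = 0.120 M⁻¹ s⁻¹)
    coupling partner + free catalyst + right-handed substrate → free catalyst + right-handed product (k = 2.30 M⁻² s⁻¹)
    coupling partner + free catalyst + left-handed substrate → free catalyst + left-handed product (k = 130 M⁻² s⁻¹)
    gas ⇌ coupling partner, rate k4*(csat - [coupling partner]) (kL = 2.60 × 10⁻⁴ s⁻¹)

The flask gives 12.8%, and 15.0% after ash. Oak adds 10 points, elm 2.9 points, ash 2.2 points, so oak is best. In this flask, left-handed coupling had done half of its turnover up to 12 h by 4.95 h, and free catalyst stood at 43.6% of the catalyst charged at 6.00 h. By 12.0 h coupling partner had risen to 0.584 mM, with 27.8% of the catalyst free. The first chemist's ground lies at lower charges: the answer has moved 5 points at 0.0758 mM, while upward it stays within 5 points up to at least 2.0 mM. T carries this flask's 7.56% at 6.00 h to 12.4% at 12 h. Carried on to 30 h, 12.8% becomes 20.7%; the flask read then holds 21.1%.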